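Start with the easy step: write down what stands in this closed flask and what you want from it.

free monomer 0.67 M; initiator 5.5 mM; time 4.0 h

    free monomer + initiator → living end + monomer in chains (k1 = 0.0889 L mol⁻¹ min⁻¹)
    free monomer + living end → monomer in chains + living end, rate k2*[living end]*[free monomer] (k2 = 1.94 L mol⁻¹ min⁻¹)
    monomer in chains + living end → free monomer + living end, rate k3*[living end] as long as [monomer in chains] is above zero (k3 = 0.612 min⁻¹)
    free monomer → uncatalysed product (k4 = 0.00328 min⁻¹)
    2 initiator → spent initiator (k5 = 11.2 L mol⁻¹ min⁻¹)

- a step written with two of one species runs at k times the square of its concentration and takes two of it each time
- the average divides the monomer in chains by the number of chains begun, living and dead together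
- run time (flask): 4.0 h

1. average number of monomer units in a chain (chains begun, living or dead) at 4.0 h
2. part of the free monomer that has reacted at 4.0 h

The fastest rung is the initiator. At the charge, pairing removes it at 0.123 min⁻¹ and initiation at 0.0596 min⁻¹, so pairing is faster than initiation. Dividing one loss by the other and integrating, with c(free monomer) held at its charge, gives chains begun, c(living end) = 0.00298 M.

On the next rung these ends stand constant, and free monomer becomes pseudo-first-order. Growth and uncatalysed loss together take it at 0.00906 min⁻¹, a time of 110 min, far longer than the initiator's starting life of 5.47 min. As long as monomer in chains stands above zero, return from chains runs at a steady k3·c(living end), so c(free monomer) decays exponentially towards 0.201 M, its target level, where return balances growth and uncatalysed loss at constant living ends. This is no end state of the flask: at that level growth is slower than return, so chains shrink, and the reckoning holds as long as some remain.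

At 4.0 h this gives c(free monomer) = 0.255 M, so 62.0% has reacted. Integrating the uncatalysed loss gives 0.309 M of product. The remainder, 0.107 M, is in chains, which makes 35.9 units per chain.

The forecast gave 33 (from 27 to 39) and 62% (from 58% to 66%), on the ground that “Initiation competes with initiator self-destruction”.

The simulation gives 33.1 units per chain and 61.6% reacted.

Now read the same flask at 6.0 h, where the simulated neighbour still holds 6.33% of the charged free monomer in chains, with the target level unchanged at 0.201 M. The reckoning puts c(free monomer) at 0.219 M, just above that level, with 67.3% reacted. Product comes to 0.401 M, which leaves 16.8 units per chain. The simulated neighbour has 67.2% reacted and 14.4 units per chain.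

The numbers of this flask were set for the occasion; the rest is arithmetic.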